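The ratio of first to second nucleophile charged is 0.600 in the noon run and 1.40 in the midnight run, and the flask stands between them at 0.900.

| setting | noon | midnight | flask |
|---|---|---|---|
| substrate | 0.20 M | 0.20 M | 0.20 M |
| first nucleophile | 0.60 equiv | 1.4 equiv | 0.900 equiv |
| second nucleophile | 1 equiv | 1 equiv | 1.00 equiv |
| protic impurity | 0.20 M | 0.20 M | 0.200 M |
| remark | run made earlier | run made earlier |  |
| time |  |  | 6.0 h |

| run | time / h | target / % | substrate / % |
|---|---|---|---|
| noon | 0.333 | 0 | 94 |
| noon | 0.833 | 1 | 90 |
| noon | 1.50 | 2 | 86 |
| noon | 2.50 | 4 | 76 |
| noon | 4.00 | 7 | 72 |
| midnight | 0.250 | 0 | 98 |
| midnight | 0.500 | 5 | 93 |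
| midnight | 1.00 | 5 | 87 |
| midnight | 2.00 | 8 | 78 |
| midnight | 4.00 | 15 | 66 |

(standard deviation of a reading: 1.5 percentage points)

- concentration of target at 6.0 h, in M
- concentration of substrate at 6.0 h, in M
- concentration of other capture product at 6.0 h, in M



Does the first nucleophile set how fast the substrate goes? Very little. By 4.00 h the noon run has lost 28 percentage points of its substrate and the midnight run 34 points, so the reading of the loss grew by a factor 1.21, less than the factor 2.33 in the charge. I therefore reckon the loss as pseudo-first-order in the substrate's own fraction over the stretch I extend, with the first nucleophile entering weakly.

What does it change, then? Where the substrate goes. Target at that time reads 7 % in the noon run and 15 % in the midnight run, twice as much. I picture one reactive intermediate for which the nucleophiles compete, so target over other capture product should equal a constant times the nucleophile ratio. Counting all other lost substrate as other capture product, that product ratio is 0.333 at noon and 0.789 at midnight. Dividing by the charged ratios gives 0.556 and 0.564, and their mean is r, the capture ratio, a selectivity factor: 0.560.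

Isn't that fragile? Yes: it rests on an assumed closed balance and on a target reading of 7 % with scatter 1.5 points, so r is a reading.

For the flask I expect a product ratio of 0.504, so target takes a share 0.335 of lost substrate. Interpolating between the runs, I expect 0.698 of the flask's substrate to stand at 4.00 h. The midnight run's last interval gives a loss of 0.0835 /h, which leaves 0.590 at 6.0 h. My fractions are therefore 0.137 target and 0.273 other capture product.

The forecast, holding that “the substrate forms a reactive intermediate, which is then partitioned between capture routes”, gives 0.027 M target, 0.116 M substrate and 0.057 M other capture product; target over the sum of the two products in these printed values is 0.321, below my 0.335.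

The flask gives 0.0232 M target, 0.123 M substrate and 0.0536 M other capture product, which are fractions 0.116, 0.615 and 0.268 of the charge.

    substrate ⇌ intermediate (K = 0.00134, k = 0.0854 /min)
    first nucleophile + intermediate → target (k = 2.52 /M/min)
    second nucleophile + intermediate → other capture product (k = 6.50 /M/min)
    second nucleophile → decomposed reagent (k = 0.00236 /min)
    first nucleophile + protic impurity → quenched reagent (k = 0.00966 /M/min)

At 6.00 h the flask's second nucleophile goes to decomposed reagent 2.2 times as fast as to other capture product, and 26.8 % of its charge remains, less than the 61.5 % of substrate. In the flask, target over other capture product is 0.433 against the 0.504 reckoned from r. With 2.50 equiv of second nucleophile in the same flask, r gives 0.202, and that neighbour holds 0.166.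

The numbers in the tables were generated by integration for substances that don't exist.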